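The 14-membered carbocycle is opened at the C8–C9 single bond, where the E-trisubstituted C7=C8 alkene meets the unfunctionalised C9–C11 chain, far from the cis-fused α-methylene-γ-lactone (C1, C14, C15, C16) and the C3–C4 epoxide; that remoteness is the feature the key step uses. One operation, hydroboration of a terminal alkene with 9-BBN followed by intramolecular B-alkyl Suzuki–Miyaura coupling with an (E)-alkenyl iodide, forms C8–C9 and closes the macrocycle with the alkene geometry already set. The precursor is a seco acetate carrying the finished lactone, epoxide and all six stereocentres, assembled from two Sharpless-derived fragments by an indium-mediated Barbier allylation–lactonisation.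

Key step: step 16

Remark: cembrane numbering is used for the target and its precursors (C1 and C14 are the lactone ring carbons, C13 bears the acetate); the epoxidation of the Z-allylic alcohol in step 11 is assumed to give enriched, not pure, material, whose minor antipode would be removed as a diastereomer after step 14.

Step 1
Reactants: 1 geranyl acetate
Product: 2 (2E)-3-methyl-6-oxohex-2-en-1-yl acetate
Conditions: O3 (ca. 1 equiv), CH2Cl2/pyridine, −78 °C; then Me2S, −78 °C → rt
Reagents that add atoms: ozone, [O-][O+]=O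
Why: Chemoselective ozonolysis should cleave the electron-rich 6,7-alkene in preference to the 2,3-alkene, which is deactivated by the allylic acetate, and reductive work-up gives the aldehyde.

Step 2
Reactants: 2 (2E)-3-methyl-6-oxohex-2-en-1-yl acetate
Product: 4 (2E)-3-methylhept-2-en-6-yn-1-ol, via hydroxy aldehyde 3 (not isolated)
Conditions: K2CO3 (cat.), MeOH, 0 °C; then dimethyl (1-diazo-2-oxopropyl)phosphonate, K2CO3, MeOH, 0 °C → rt
Reagents that add atoms: dimethyl (1-diazo-2-oxopropyl)phosphonate, COP(=O)(OC)C(=[N+]=[N-])C(C)=O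
Why: Carbonate-catalysed methanolysis removes the acetate, and the Ohira–Bestmann form of the Seyferth–Gilbert homologation then converts the aldehyde into the terminal alkyne under the same mild base without touching the trisubstituted alkene.

Step 3
Reactants: 4 (2E)-3-methylhept-2-en-6-yn-1-ol
Product: 6 (2E)-3-methyloct-2-en-6-yn-1-ol, via dilithium alkoxide acetylide 5 (not isolated)
Conditions: n-BuLi (2.1 equiv), THF, −78 → −20 °C; MeI (1.1 equiv), −78 °C → rt; then H2O
Reagents that add atoms: iodomethane, CI
Why: Alkylation of an alkynol dianion should be C-selective, because the acetylide carbon is far more nucleophilic towards one equivalent of MeI in THF than the lithium alkoxide.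

Step 4
Reactants: 6 (2E)-3-methyloct-2-en-6-yn-1-ol
Product: 8 (2E,6E)-7-iodo-3-methylocta-2,6-dien-1-ol, via alkenylzirconocene chloride 7 (not isolated)
Conditions: Cp2Zr(H)Cl (2.5–3 equiv), THF, rt → 40 °C; then I2, THF, 0 °C
Reagents that add atoms: iodine, II
Why: Hydrozirconation–iodinolysis: syn addition of Zr–H, equilibrated by excess hydride to place zirconium on the methyl-bearing carbon, followed by iodinolysis with retention, should give the (E)-2-iodo-2-alkene, while the hindered allylic alkene does not react.

Step 5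
Reactants: 8 (2E,6E)-7-iodo-3-methylocta-2,6-dien-1-ol
Product: 9 [(2R,3R)-3-[(3E)-4-iodopent-3-en-1-yl]-3-methyloxiran-2-yl]methanol
Conditions: Ti(OiPr)4 (10 mol%), D-(−)-diethyl tartrate (12 mol%), t-BuOOH, 4 Å molecular sieves, CH2Cl2, −20 °C
Reagents that add atoms: tert-butyl hydroperoxide, CC(C)(C)OO
Why: Sharpless asymmetric epoxidation oxidises only the allylic alkene, and D-(−)-tartrate should give the (2R,3R) epoxide of this geraniol-type E-alcohol, which sets C3 and C4 of the target.

Step 6
Reactants: 9 [(2R,3R)-3-[(3E)-4-iodopent-3-en-1-yl]-3-methyloxiran-2-yl]methanol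
Product: 10 [(2R,3R)-3-[(3E)-4-iodopent-3-en-1-yl]-3-methyloxiran-2-yl]methyl 4-methylbenzenesulfonate
Conditions: TsCl, Et3N, DMAP (cat.), CH2Cl2, 0 °C
Reagents that add atoms: 4-methylbenzenesulfonyl chloride, Cc1ccc(cc1)S(Cl)(=O)=O
Why: Sulfonylation of the primary alcohol under mild base leaves the epoxide and both stereocentres untouched.

Step 7
Reactants: 10 [(2R,3R)-3-[(3E)-4-iodopent-3-en-1-yl]-3-methyloxiran-2-yl]methyl 4-methylbenzenesulfonate
Product: 11 (2R,3R)-2-[(3E)-4-iodopent-3-en-1-yl]-2-methyl-3-(prop-2-en-1-yl)oxirane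
Conditions: CH2=CHMgBr (2 equiv), CuI (10 mol%), THF, −40 → −20 °C
Reagents that add atoms: vinylmagnesium bromide, C=C[Mg]Br
Why: Copper-catalysed Grignard cross-coupling by SN2 displacement of the primary epoxy tosylate should outrun attack on the hindered trisubstituted epoxide and reaction at the alkenyl iodide at this temperature.

Step 8
Reactants: 11 (2R,3R)-2-[(3E)-4-iodopent-3-en-1-yl]-2-methyl-3-(prop-2-en-1-yl)oxirane; 12 methyl 2-(bromomethyl)prop-2-enoate
Product: 13 methyl (2Z)-2-(bromomethyl)-4-[(2R,3R)-3-[(3E)-4-iodopent-3-en-1-yl]-3-methyloxiran-2-yl]but-2-enoate (fragment 1)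
Conditions: 12 (5 equiv), second-generation Hoveyda–Grubbs catalyst (5–10 mol%), CH2Cl2, 40 °C
Reagents that add atoms: none
Why: Olefin cross-metathesis of the only monosubstituted alkene with an excess of a 2-substituted acrylate that does not homodimerise should give the thermodynamically preferred isomer with the ester trans to the chain (the Z bromide), the phosphine-free catalyst avoiding quaternisation by the allylic bromide and the trisubstituted iodoalkene staying inert.

Step 9
Reactants: 14 prop-2-yn-1-ol; 15 3-bromoprop-1-ene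
Product: 16 hex-5-en-2-yn-1-ol
Conditions: CuI (cat.), K2CO3, NaI, DMF, rt
Reagents that add atoms: none
Why: Copper-mediated coupling of the terminal alkyne, as its copper acetylide, with the allylic bromide gives the skipped enyne directly on the free alcohol.

Step 10
Reactants: 16 hex-5-en-2-yn-1-ol
Product: 17 (2Z)-hexa-2,5-dien-1-ol
Conditions: H2 (1 atm, 1 equiv), Pd/CaCO3 poisoned with Pb(OAc)2, quinoline, EtOAc, rt
Reagents that add atoms: none
Why: Semihydrogenation on the poisoned palladium surface delivers both hydrogens syn to the alkyne, which binds more strongly than the terminal alkene, so the Z-alkene should form before the vinyl group is reduced.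

Step 11
Reactants: 17 (2Z)-hexa-2,5-dien-1-ol
Product: 18 [(2S,3R)-3-(prop-2-en-1-yl)oxiran-2-yl]methanol
Conditions: Ti(OiPr)4 (1 equiv), L-(+)-diethyl tartrate (1.2 equiv), t-BuOOH, 4 Å molecular sieves, CH2Cl2, −20 °C
Reagents that add atoms: tert-butyl hydroperoxide, CC(C)(C)OO
Why: Sharpless asymmetric epoxidation of the Z-allylic alcohol with L-(+)-tartrate should give the (2S,3R) cis-epoxide, the isolated terminal alkene being inert to the titanium peroxide.

Step 12
Reactants: 18 [(2S,3R)-3-(prop-2-en-1-yl)oxiran-2-yl]methanol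
Product: 19 (2R,3S)-3-methylhex-5-ene-1,2-diol
Conditions: AlMe3 (3 equiv), hexane/CH2Cl2, 0 °C → rt; aq. potassium sodium tartrate
Reagents that add atoms: trimethylaluminium, C[Al](C)C
Why: Ring opening of a 2,3-epoxy alcohol by AlMe3, directed by the aluminium alkoxide, transfers methyl to the carbon remote from the hydroxymethyl group with inversion, which sets C12 and leaves the C13 oxygen in place.

Step 13
Reactants: 19 (2R,3S)-3-methylhex-5-ene-1,2-diol
Product: 20 (2R,3S)-2-hydroxy-3-methylhex-5-enal (fragment 2)
Conditions: TEMPO (10 mol%), PhI(OAc)2 (1.1 equiv), CH2Cl2, 0 °C → rt; used crude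
Reagents that add atoms: none
Why: Oxoammonium-mediated (TEMPO) oxidation is selective for the primary over the secondary hydroxyl and runs without base, so the α-hydroxy aldehyde should form without epimerisation and be usable directly in water, where any dimer dissociates.

Step 14
Reactants: 13 methyl (2Z)-2-(bromomethyl)-4-[(2R,3R)-3-[(3E)-4-iodopent-3-en-1-yl]-3-methyloxiran-2-yl]but-2-enoate; 20 (2R,3S)-2-hydroxy-3-methylhex-5-enal
Product: 22 (4S,5R)-5-[(1R,2S)-1-hydroxy-2-methylpent-4-en-1-yl]-4-{[(2R,3R)-3-[(3E)-4-iodopent-3-en-1-yl]-3-methyloxiran-2-yl]methyl}-3-methylideneoxolan-2-one, via dihydroxy ester 21 (not isolated)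
Conditions: In powder, THF/H2O (1:1), rt; then DBU (cat.), CH2Cl2, 0 °C
Reagents that add atoms: none
Why: Indium-mediated Barbier allylation in water: the allylindium attacks the aldehyde at its γ-carbon (C1) through a chair-like six-membered transition state, chelation of indium by the free C13 hydroxyl should give the 13,14-syn diol, the Z geometry should give the C1/C14 syn adduct, and base-catalysed 5-exo acyl transfer closes this to the cis γ-lactone with loss of methanol.

Step 15
Reactants: 22 (4S,5R)-5-[(1R,2S)-1-hydroxy-2-methylpent-4-en-1-yl]-4-{[(2R,3R)-3-[(3E)-4-iodopent-3-en-1-yl]-3-methyloxiran-2-yl]methyl}-3-methylideneoxolan-2-one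
Product: 23 (1R,2S)-1-[(2R,3S)-3-{[(2R,3R)-3-[(3E)-4-iodopent-3-en-1-yl]-3-methyloxiran-2-yl]methyl}-4-methylidene-5-oxooxolan-2-yl]-2-methylpent-4-en-1-yl acetate (seco acetate)
Conditions: Ac2O, pyridine, DMAP (cat.), CH2Cl2, 0 °C → rt
Reagents that add atoms: acetic anhydride, CC(=O)OC(C)=O
Why: Nucleophile-catalysed acylation of the only free hydroxyl installs the C13 acetate with retention and removes the last protic group before hydroboration.

Step 16
Reactants: 23 (1R,2S)-1-[(2R,3S)-3-{[(2R,3R)-3-[(3E)-4-iodopent-3-en-1-yl]-3-methyloxiran-2-yl]methyl}-4-methylidene-5-oxooxolan-2-yl]-2-methylpent-4-en-1-yl acetate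
Product: 25 eupalmerin acetate, via alkylborane 24 (not isolated)
Conditions: 9-BBN (1.2 equiv), THF, 0 °C → rt; then slow addition to PdCl2(dppf) (20 mol%), AsPh3 (40 mol%), Cs2CO3 (3 equiv), DMF/THF/H2O, ca. 1 mM, rt → 45 °C
Reagents that add atoms: none
Why: 9-BBN should add anti-Markovnikov to the only monosubstituted alkene (C9=C10) and place boron on C9, because the exocyclic methylene is conjugated and electron-poor, the iodoalkene is trisubstituted, and the epoxide, acetate and lactone are inert to this borane at room temperature. Zerovalent palladium, formed in the flask from the divalent precatalyst, inserts into the C8–I bond with retention, the base-activated borane transfers the primary C9 alkyl group, and reductive elimination forms the C8–C9 bond. The closest known reaction type is the intramolecular B-alkyl Suzuki–Miyaura coupling of a 9-BBN alkylborane with an alkenyl iodide, which is established for macrocycles and for trisubstituted alkenes from 2-iodo-2-alkenes. The 14-membered carbocycle is closed end to end, by joining the two chain termini of the seco compound, under high dilution and slow addition so that cyclisation should outrun oligomerisation. No stereocentre is formed; the E geometry of C7=C8 is fixed in the acyclic iodide and retained, and C1, C3, C4, C12, C13 and C14 lie away from the reacting carbons. AsPh3 and the mild carbonate base at modest temperature should keep transmetalation faster than β-hydride elimination and spare the acetate and the methylene lactone.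

Compound list
1 | geranyl acetate, (2E)-3,7-dimethylocta-2,6-dien-1-yl acetate | CC(C)=CCC/C(C)=C/COC(C)=O | starting material
2 | (2E)-3-methyl-6-oxohex-2-en-1-yl acetate | CC(=O)OC/C=C(\C)CCC=O | intermediate
3 | (4E)-6-hydroxy-4-methylhex-4-enal (hydroxy aldehyde) | O=CCC/C(C)=C/CO | intermediate (not isolated)
4 | (2E)-3-methylhept-2-en-6-yn-1-ol | C#CCC/C(C)=C/CO | intermediate
5 | dilithium alkoxide acetylide of 4 | [Li]C#CCC/C(C)=C/CO[Li] | intermediate (not isolated)
6 | (2E)-3-methyloct-2-en-6-yn-1-ol | CC#CCC/C(C)=C/CO | intermediate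
7 | (E)-alkenylzirconocene chloride from 6, zirconium on C7, oxygen bound as zirconocene chloride alkoxide | Cl[Zr](C1C=CC=C1)(C1C=CC=C1)OC/C=C(\C)CC/C=C(\C)[Zr](Cl)(C1C=CC=C1)C1C=CC=C1 | intermediate (not isolated)
8 | (2E,6E)-7-iodo-3-methylocta-2,6-dien-1-ol | OC/C=C(\C)CC/C=C(\C)I | intermediate
9 | [(2R,3R)-3-[(3E)-4-iodopent-3-en-1-yl]-3-methyloxiran-2-yl]methanol | OC[C@H]1O[C@]1(C)CC/C=C(\C)I | intermediate
10 | [(2R,3R)-3-[(3E)-4-iodopent-3-en-1-yl]-3-methyloxiran-2-yl]methyl 4-methylbenzenesulfonate | Cc1ccc(cc1)S(=O)(=O)OC[C@H]1O[C@]1(C)CC/C=C(\C)I | intermediate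
11 | (2R,3R)-2-[(3E)-4-iodopent-3-en-1-yl]-2-methyl-3-(prop-2-en-1-yl)oxirane (C1–C8 allyl epoxide) | C=CC[C@H]1O[C@]1(C)CC/C=C(\C)I | intermediate
12 | methyl 2-(bromomethyl)prop-2-enoate | C=C(CBr)C(=O)OC | starting material
13 | methyl (2Z)-2-(bromomethyl)-4-[(2R,3R)-3-[(3E)-4-iodopent-3-en-1-yl]-3-methyloxiran-2-yl]but-2-enoate (fragment 1) | COC(=O)/C(CBr)=C/C[C@H]1O[C@]1(C)CC/C=C(\C)I | intermediate
14 | prop-2-yn-1-ol (propargyl alcohol) | C#CCO | starting material
15 | 3-bromoprop-1-ene (allyl bromide) | C=CCBr | starting material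
16 | hex-5-en-2-yn-1-ol | C=CCC#CCO | intermediate
17 | (2Z)-hexa-2,5-dien-1-ol | OC/C=C\CC=C | intermediate
18 | [(2S,3R)-3-(prop-2-en-1-yl)oxiran-2-yl]methanol (cis-epoxy alcohol) | OC[C@@H]1O[C@@H]1CC=C | intermediate
19 | (2R,3S)-3-methylhex-5-ene-1,2-diol | OC[C@H](O)[C@@H](C)CC=C | intermediate
20 | (2R,3S)-2-hydroxy-3-methylhex-5-enal (fragment 2) | O=C[C@H](O)[C@@H](C)CC=C | intermediate
21 | methyl (3S,4R,5R,6S)-4,5-dihydroxy-6-methyl-2-methylidene-3-{[(2R,3R)-3-[(3E)-4-iodopent-3-en-1-yl]-3-methyloxiran-2-yl]methyl}non-8-enoate (dihydroxy ester) | C=C(C(=O)OC)[C@H](C[C@H]1O[C@]1(C)CC/C=C(\C)I)[C@@H](O)[C@H](O)[C@@H](C)CC=C | intermediate (not isolated)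
22 | (4S,5R)-5-[(1R,2S)-1-hydroxy-2-methylpent-4-en-1-yl]-4-{[(2R,3R)-3-[(3E)-4-iodopent-3-en-1-yl]-3-methyloxiran-2-yl]methyl}-3-methylideneoxolan-2-one (seco hydroxy lactone, cis) | C=C1C(=O)O[C@@H]([C@H](O)[C@@H](C)CC=C)[C@H]1C[C@H]2O[C@]2(C)CC/C=C(\C)I | intermediate
23 | (1R,2S)-1-[(2R,3S)-3-{[(2R,3R)-3-[(3E)-4-iodopent-3-en-1-yl]-3-methyloxiran-2-yl]methyl}-4-methylidene-5-oxooxolan-2-yl]-2-methylpent-4-en-1-yl acetate (seco acetate) | C=C1C(=O)O[C@@H]([C@H](OC(C)=O)[C@@H](C)CC=C)[C@H]1C[C@H]2O[C@]2(C)CC/C=C(\C)I | intermediate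
24 | B-alkyl-9-borabicyclo[3.3.1]nonane from 23, boron on C9 | C=C1C(=O)O[C@@H]([C@H](OC(C)=O)[C@@H](C)CCCB3C4CCCC3CCC4)[C@H]1C[C@H]2O[C@]2(C)CC/C=C(\C)I | intermediate (not isolated)
25 | eupalmerin acetate, (1S,3R,4R,7E,12S,13R,14R) in cembrane numbering | C=C1C(=O)O[C@H]2[C@H](OC(C)=O)[C@@H](C)CCC/C(C)=C/CC[C@@]3(C)O[C@@H]3C[C@@H]12 | target

Total step count: 16
Longest linear sequence: 11 steps (steps 1–8, then 14–16)

Steps most likely to fail

Step 16. The hydroboration may not discriminate cleanly between the terminal alkene and the exocyclic methylene of the lactone. Under aqueous carbonate the methylene lactone may also suffer conjugate addition, and the slow ring closure may lose out to oligomerisation or protodeboronation. The fallback masks the Michael acceptor. Setting out from 23, conjugate addition of Me2NH (THF, 0 °C) would give the dimethylaminomethyl seco lactone F1. Hydroboration with 9-BBN, with one extra equivalent to allow for amine–borane complexation, would give the alkylborane F2, which would be cyclised under the same palladium conditions to the macrocyclic amino lactone F3. MeI would then give the quaternary ammonium iodide F4, and NaHCO3 would eliminate trimethylamine to restore the methylene lactone, coming back to the route at 25.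

Step 8. Homodimerisation of 11 may outrun the slow cross-coupling with the hindered, electron-poor 1,1-disubstituted partner, and the allylic bromide may shorten the life of the ruthenium carbene. The fallback avoids metathesis and builds the same bromide by allylic transposition of a Morita–Baylis–Hillman-type alcohol. Setting out from 11, Lemieux–Johnson cleavage (OsO4 cat., NaIO4, 2,6-lutidine, dioxane/H2O) would give the epoxy aldehyde F5, used at once. Addition of the α-(methoxycarbonyl)vinylalane made from methyl propiolate, iBu2AlH and N-methylmorpholine N-oxide in THF at 0 °C would give the allylic alcohol F6; both carbinol epimers serve. NBS/Me2S in CH2Cl2 would then convert it with SN2′ transposition into the (Z)-bromide, coming back to the route at 13.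

Step 14. Facial selectivity at C14 may be poor if the free hydroxy aldehyde reacts through its dimer or without chelation. The α-centre may epimerise, indium salts may open the epoxide, and ring closure may go through the C13 hydroxyl to the six-membered lactone.

Further compounds
F1 | step 16 | dimethylaminomethyl seco lactone (Me2NH adduct of 23, C15 epimers) | CN(C)CC1C(=O)O[C@@H]([C@H](OC(C)=O)[C@@H](C)CC=C)[C@H]1C[C@H]2O[C@]2(C)CC/C=C(\C)I
F2 | step 16 | B-alkyl-9-borabicyclo[3.3.1]nonane from F1 | CN(C)CC1C(=O)O[C@@H]([C@H](OC(C)=O)[C@@H](C)CCCB3C4CCCC3CCC4)[C@H]1C[C@H]2O[C@]2(C)CC/C=C(\C)I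
F3 | step 16 | macrocyclic amino lactone (Me2NH adduct of 25) | CN(C)CC1C(=O)O[C@H]2[C@H](OC(C)=O)[C@@H](C)CCC/C(C)=C/CC[C@@]3(C)O[C@@H]3C[C@@H]12
F4 | step 16 | quaternary ammonium iodide of F3 | C[N+](C)(C)CC1C(=O)O[C@H]2[C@H](OC(C)=O)[C@@H](C)CCC/C(C)=C/CC[C@@]3(C)O[C@@H]3C[C@@H]12.[I-]
F5 | step 8 | 2-[(2R,3R)-3-[(3E)-4-iodopent-3-en-1-yl]-3-methyloxiran-2-yl]acetaldehyde | O=CC[C@H]1O[C@]1(C)CC/C=C(\C)I
F6 | step 8 | methyl 3-hydroxy-4-[(2R,3R)-3-[(3E)-4-iodopent-3-en-1-yl]-3-methyloxiran-2-yl]-2-methylidenebutanoate (carbinol epimers) | COC(=O)C(=C)C(O)C[C@H]1O[C@]1(C)CC/C=C(\C)I
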